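The ten-membered carbocycle (C1–C10) is opened at the C3 ketone, which sits between sp3 C2 and sp2 C4 of the ring-Z C4=C5 enone, so C3 can come from carbon monoxide. In one operation the C1=C2 vinyl group of a seco compound is hydroborated and the primary alkylborane is joined through CO to the C4 vinyl iodide: C2–C3 and C3–C4 form, the ring closes and the enone geometry is inherited from the iodide. The seco precursor is a cis-disubstituted γ-lactone (O–C6, C7, C11, C12) that carries the (Z)-iodoalkene on C6 and, on C7, the chain with the C8 (R)-2-methylbutanoate and the C10 silyloxy vinyl carbinol.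

Key step: step 15

Remark: atom numbers follow the germacrane skeleton (ring C1–C10, lactone carbons C11 and C12, exocyclic methylene C13, methyl C14 on C10, hydroxymethyl C15 on C4); TBDPS = tert-butyldiphenylsilyl, TES = triethylsilyl.
Remark: the target is taken as the C3 keto C10 alcohol as drawn; it may equilibrate with its transannular 3,10-hemiketal, a ring–chain tautomer.
Remark: O15 is carried as the TBDPS ether so that it outlasts the acidic methanol of step 16, which has to remove the tertiary TES ether on O10.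
Remark: C10 is brought in preformed from (R)-2-methylglycidol, because chelate-controlled vinyl addition to a C8-hydroxy methyl ketone would be expected to give the 1,3-anti diol (the C10 epimer); C8 is then set by Felkin–Anh reduction.

Step 1
Reactants: 1 but-2-yne-1,4-diol
Product: 2 4-[(tert-butyldiphenylsilyl)oxy]but-2-yn-1-ol
Conditions: t-BuPh2SiCl (0.3 equiv), imidazole, DMF, 0 to 23 °C (1 in threefold excess)
Reagents that add atoms: tert-butyl(chloro)diphenylsilane, CC(C)(C)[Si](Cl)(c1ccccc1)c1ccccc1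
Why: Statistical monosilylation of a symmetrical diol used in excess (imidazole-promoted O-silylation) leaves one propargylic hydroxyl free to direct the next step.

Step 2
Reactants: 2 4-[(tert-butyldiphenylsilyl)oxy]but-2-yn-1-ol
Product: 4 (Z)-4-[(tert-butyldiphenylsilyl)oxy]-3-iodobut-2-en-1-ol, via cyclic vinylalanate 3 (not isolated)
Conditions: NaAlH2(OCH2CH2OMe)2, THF, 0 to 23 °C; EtOAc; then I2, −78 to 0 °C
Reagents that add atoms: iodine, [I][I]
Why: Hydroxyl-directed trans-hydroalumination of the propargylic alcohol puts hydride on the proximal alkyne carbon (C5) and aluminium on the distal one (C4) in alanate 3, and iodinolysis of the C–Al bond with retention gives the Z iodide with iodine cis to the hydroxymethyl group.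

Step 3
Reactants: 4 (Z)-4-[(tert-butyldiphenylsilyl)oxy]-3-iodobut-2-en-1-ol
Product: 5 (Z)-4-[(tert-butyldiphenylsilyl)oxy]-3-iodobut-2-enal
Conditions: MnO2, CH2Cl2, 23 °C
Reagents that add atoms: none
Why: MnO2 oxidises the allylic alcohol to the enal under neutral conditions that leave the Z geometry and the silyl ether untouched (allylic oxidation).

Step 4
Reactants: 6 (R)-4-benzyloxazolidin-2-one, 7 methyl 4-chloro-4-oxobutanoate
Product: 8 methyl 4-[(R)-4-benzyl-2-oxooxazolidin-3-yl]-4-oxobutanoate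
Conditions: n-BuLi, THF, −78 °C; then 7, −78 to 0 °C
Reagents that add atoms: none
Why: N-Acylation of the lithiated oxazolidinone by the acid chloride is fast at −78 °C and leaves the methyl ester alone.

Step 5
Reactants: 8 methyl 4-[(R)-4-benzyl-2-oxooxazolidin-3-yl]-4-oxobutanoate, 5 (Z)-4-[(tert-butyldiphenylsilyl)oxy]-3-iodobut-2-enal
Product: 11 (R)-4-benzyl-3-{(2R,3S)-2-[(Z)-3-[(tert-butyldiphenylsilyl)oxy]-2-iodoprop-1-en-1-yl]-5-oxooxolane-3-carbonyl}oxazolidin-2-one, via trimethylsilyl ether 9 (not isolated), via hydroxy ester 10 (not isolated)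
Conditions: MgCl2 (0.2 equiv), Et3N, Me3SiCl, EtOAc, 23 °C; then PPTS, MeOH, 23 °C; then CSA (cat.), CH2Cl2, 23 °C
Reagents that add atoms: none
Why: Magnesium-halide-catalysed Evans anti-aldol reaction: the chelated Z magnesium enolate of 8 should react through a boat transition state on the face away from the benzyl group, which sets C7 and places the C6 oxygen anti to the C11 branch (trapped as 9), and mild acid then frees the hydroxyl of 10, which closes onto the methyl ester to the cis-disubstituted lactone.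

Step 6
Reactants: 11 (R)-4-benzyl-3-{(2R,3S)-2-[(Z)-3-[(tert-butyldiphenylsilyl)oxy]-2-iodoprop-1-en-1-yl]-5-oxooxolane-3-carbonyl}oxazolidin-2-one
Product: 12 (2R,3S)-2-[(Z)-3-[(tert-butyldiphenylsilyl)oxy]-2-iodoprop-1-en-1-yl]-5-oxooxolane-3-carboxylic acid
Conditions: LiOH, H2O2, THF/H2O, 0 °C; Na2SO3; aq. HCl (pH 2)
Reagents that add atoms: hydrogen peroxide, OO
Why: Hydroperoxide attacks the exocyclic imide carbonyl selectively (Evans auxiliary cleavage), the percarboxylate is reduced by sulfite, any opened lactone recloses on acidification, and no stereocenter is touched.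

Step 7
Reactants: 13 (R)-(2-methyloxiran-2-yl)methanol
Product: 14 (R)-2-methyl-3-(phenylsulfonyl)propane-1,2-diol
Conditions: PhSO2Na, H2O/EtOH, 70 °C
Reagents that add atoms: sodium benzenesulfinate, [Na+].[O-]S(=O)c1ccccc1
Why: The sulfinate sulfur opens the epoxide by SN2 attack at its unsubstituted CH2 carbon (the future C9), so the C10–O bond and the C10 configuration are untouched.

Step 8
Reactants: 14 (R)-2-methyl-3-(phenylsulfonyl)propane-1,2-diol
Product: 15 (R)-2-methyl-3-(phenylsulfonyl)-1,2-bis[(triethylsilyl)oxy]propane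
Conditions: Et3SiOTf (2.4 equiv), 2,6-lutidine, CH2Cl2, 0 °C
Reagents that add atoms: triethylsilyl trifluoromethanesulfonate, CC[Si](CC)(CC)OS(=O)(=O)C(F)(F)F
Why: The silyl triflate silylates both the primary and the hindered tertiary hydroxyl (O-silylation), the tertiary ether being the O10 protecting group carried to the ring closure.

Step 9
Reactants: 15 (R)-2-methyl-3-(phenylsulfonyl)-1,2-bis[(triethylsilyl)oxy]propane
Product: 16 (R)-2-methyl-3-(phenylsulfonyl)-2-[(triethylsilyl)oxy]propanal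
Conditions: (COCl)2, DMSO, CH2Cl2, −78 to −40 °C; Et3N, −78 to 0 °C
Reagents that add atoms: none
Why: Under Swern conditions a primary triethylsilyl ether is converted directly into the aldehyde through its alkoxysulfonium salt, whereas the tertiary silyl ether cannot react, so deprotection and oxidation of C1 are merged.

Step 10
Reactants: 16 (R)-2-methyl-3-(phenylsulfonyl)-2-[(triethylsilyl)oxy]propanal
Product: 17 (R)-triethyl{[2-methyl-1-(phenylsulfonyl)but-3-en-2-yl]oxy}silane
Conditions: Ph3PCH3Br, KN(SiMe3)2, THF, −78 to 0 °C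
Reagents that add atoms: methyltriphenylphosphonium bromide, C[P+](c1ccccc1)(c1ccccc1)c1ccccc1.[Br-]
Why: Wittig methylenation of the non-enolisable aldehyde gives the C1=C2 vinyl group, the ylide being too weak a base to deprotonate the sulfone.

Step 11
Reactants: 12 (2R,3S)-2-[(Z)-3-[(tert-butyldiphenylsilyl)oxy]-2-iodoprop-1-en-1-yl]-5-oxooxolane-3-carboxylic acid, 17 (R)-triethyl{[2-methyl-1-(phenylsulfonyl)but-3-en-2-yl]oxy}silane
Product: 19 (4S,5R)-5-[(Z)-3-[(tert-butyldiphenylsilyl)oxy]-2-iodoprop-1-en-1-yl]-4-{(3R)-3-methyl-2-(phenylsulfonyl)-3-[(triethylsilyl)oxy]pent-4-enoyl}oxolan-2-one (both C9 epimers), via acyl imidazolide 18 (not isolated)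
Conditions: 12, CDI, THF, 23 °C; cannulated into 17 (2.1 equiv)/n-BuLi (2.0 equiv), THF, −78 °C; aq. NH4Cl
Reagents that add atoms: none
Why: C-Acylation of the α-sulfonyl carbanion by the N-acylimidazole (Claisen-type condensation) forms C8–C9 with the C10 stereocenter already in place, the second equivalent of carbanion deprotonates the β-keto sulfone at C9 and so protects C7 from epimerisation, and the new C9 stereocenter is erased in the next step.

Step 12
Reactants: 19 (4S,5R)-5-[(Z)-3-[(tert-butyldiphenylsilyl)oxy]-2-iodoprop-1-en-1-yl]-4-{(3R)-3-methyl-2-(phenylsulfonyl)-3-[(triethylsilyl)oxy]pent-4-enoyl}oxolan-2-one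
Product: 20 (4S,5R)-5-[(Z)-3-[(tert-butyldiphenylsilyl)oxy]-2-iodoprop-1-en-1-yl]-4-{(S)-3-methyl-3-[(triethylsilyl)oxy]pent-4-enoyl}oxolan-2-one
Conditions: SmI2 (2.5 equiv), THF/MeOH, −78 °C
Reagents that add atoms: none
Why: SmI2 reduces the β-keto sulfone by single-electron transfer, benzenesulfinate is expelled and the samarium enolate is protonated at C9 by methanol (reductive desulfonylation), too fast and too cold for the vinyl iodide or the lactone to react.

Step 13
Reactants: 20 (4S,5R)-5-[(Z)-3-[(tert-butyldiphenylsilyl)oxy]-2-iodoprop-1-en-1-yl]-4-{(S)-3-methyl-3-[(triethylsilyl)oxy]pent-4-enoyl}oxolan-2-one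
Product: 21 (4R,5R)-5-[(Z)-3-[(tert-butyldiphenylsilyl)oxy]-2-iodoprop-1-en-1-yl]-4-{(1R,3S)-1-hydroxy-3-methyl-3-[(triethylsilyl)oxy]pent-4-en-1-yl}oxolan-2-one
Conditions: LiBH(s-Bu)3, THF, −78 °C; AcOH, −78 °C
Reagents that add atoms: none
Why: Felkin–Anh reduction: the bulky hydride attacks the C8 ketone anti to the more substituted C7–C6 bond, which should give the 8R carbinol with the C8 oxygen anti to the C11 branch and syn to the C6 oxygen, and the cold acidic quench keeps the alkoxide from attacking the lactone.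

Step 14
Reactants: 21 (4R,5R)-5-[(Z)-3-[(tert-butyldiphenylsilyl)oxy]-2-iodoprop-1-en-1-yl]-4-{(1R,3S)-1-hydroxy-3-methyl-3-[(triethylsilyl)oxy]pent-4-en-1-yl}oxolan-2-one, 22 (R)-2-methylbutanoic acid
Product: 24 (1R,3S)-1-{(2R,3R)-2-[(Z)-3-[(tert-butyldiphenylsilyl)oxy]-2-iodoprop-1-en-1-yl]-5-oxooxolan-3-yl}-3-methyl-3-[(triethylsilyl)oxy]pent-4-en-1-yl (R)-2-methylbutanoate, via mixed anhydride 23 (not isolated)
Conditions: 22, 2,4,6-Cl3C6H2COCl, Et3N, THF, 23 °C; then 21, DMAP, toluene, 23 °C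
Reagents that add atoms: none
Why: Yamaguchi esterification through mixed anhydride 23 acylates the hindered secondary C8 hydroxyl, the only free hydroxyl, without touching the α-stereocenter of the acid.

Step 15
Reactants: 24 (1R,3S)-1-{(2R,3R)-2-[(Z)-3-[(tert-butyldiphenylsilyl)oxy]-2-iodoprop-1-en-1-yl]-5-oxooxolan-3-yl}-3-methyl-3-[(triethylsilyl)oxy]pent-4-en-1-yl (R)-2-methylbutanoate, 25 carbon monoxide
Product: 27 (3aR,4R,6R,11aS,Z)-10-{[(tert-butyldiphenylsilyl)oxy]methyl}-6-methyl-2,9-dioxo-6-[(triethylsilyl)oxy]-2,3,3a,4,5,6,7,8,9,11a-decahydrocyclodeca[b]furan-4-yl (R)-2-methylbutanoate, via B-alkyl-9-BBN borane 26 (not isolated)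
Conditions: 9-BBN, THF, 23 to 40 °C; then syringe-pump addition to Pd(PPh3)4 (15 mol%), K3PO4·H2O (3 equiv), CO (1 atm), THF/DMF, 50 °C (2 mM)
Reagents that add atoms: none
Why: 9-BBN adds only to the monosubstituted C1=C2 vinyl group (boron on C2), since the trisubstituted iodine-bearing C4=C5 alkene, the lactone and the esters do not react with this hindered borane. Oxidative addition of the C4–I bond to zerovalent palladium keeps the Z geometry, migratory insertion of CO gives the C3 acyl complex (C3–C4), the borate formed from 26 and phosphate hands over the C2 alkyl group, and reductive elimination of acyl and alkyl makes C2–C3. The closest known reaction types are the intermolecular carbonylative Suzuki–Miyaura coupling of B-alkyl-9-BBN reagents with alkenyl iodides and the B-alkyl Suzuki macrocyclisation. The ten-membered carbocycle closes by reductive elimination from an eleven-membered acyl(alkyl)palladacycle, helped by slow addition at high dilution and by the turn that the cis-lactone and the Z-alkene give the chain. No stereocenter is formed. The step needs carbonylative over direct coupling, which the CO atmosphere, the lack of a β-hydrogen pathway in the acyl complex and the strain of the nine-membered alternative should secure.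

Step 16
Reactants: 27 (3aR,4R,6R,11aS,Z)-10-{[(tert-butyldiphenylsilyl)oxy]methyl}-6-methyl-2,9-dioxo-6-[(triethylsilyl)oxy]-2,3,3a,4,5,6,7,8,9,11a-decahydrocyclodeca[b]furan-4-yl (R)-2-methylbutanoate
Product: 28 3,10-epoxy 3-O-methyl ketal of desilylated 27 (oxygen bridge from C10 to C3, methoxy on C3, C4=C5 Z, O15 TBDPS, 8-O-(R)-2-methylbutanoyl, 6S,7R,8R,10R)
Conditions: CSA (0.2 equiv), MeOH, 0 to 23 °C
Reagents that add atoms: methanol, CO
Why: Acidic methanol cleaves the tertiary triethylsilyl ether but not the bulkier TBDPS ether, the freed C10 hydroxyl adds across the ring to the C3 ketone and the hemiketal is trapped as the methyl ketal (C3 configuration fixed by the one-atom oxygen bridge), which masks the ketone and its acidic C2 hydrogens.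

Step 17
Reactants: 28 3,10-epoxy 3-O-methyl ketal
Product: 29 28 carrying a dimethylaminomethyl group on C11 (both C11 epimers)
Conditions: LiN(i-Pr)2, THF, −78 °C; CH2=NMe2 I, −78 to 0 °C
Reagents that add atoms: dimethylmethyleneiminium iodide, C=[N+](C)C.[I-]
Why: Kinetic deprotonation at C11, the only unhindered α-CH2 once the ketone is masked (the ester has only a hindered tertiary α-hydrogen), followed by Mannich reaction of the lactone enolate installs C13, and the C11 stereocenter is lost in the next step.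

Step 18
Reactants: 29 C11 dimethylaminomethyl lactone
Product: 31 28 carrying the exocyclic C11=C13 methylene, via trimethylammonium iodide 30 (not isolated)
Conditions: MeI, MeOH, 23 °C; then NaHCO3, H2O/CH2Cl2, 23 °C
Reagents that add atoms: none
Why: N-Methylation gives ammonium salt 30, whose acidic C11 hydrogen lets mild base eliminate trimethylamine (Hofmann-type E1cB elimination) to the exocyclic methylene.

Step 19
Reactants: 31 protected α-methylene lactone ketal
Product: 32 (3aR,4R,6R,11aS,Z)-6-hydroxy-10-(hydroxymethyl)-6-methyl-3-methylidene-2,9-dioxo-2,3,3a,4,5,6,7,8,9,11a-decahydrocyclodeca[b]furan-4-yl (R)-2-methylbutanoate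
Conditions: aq. HF (48%), MeCN, 0 to 23 °C
Reagents that add atoms: water, O
Why: Aqueous HF cleaves the silyl ether and hydrolyses the acid-labile methyl ketal, which releases the C3 ketone and the C10 hydroxyl, while no stereocenter is affected and the α-methylene lactone and the ester should be stable.

Compound list
1 | but-2-yne-1,4-diol | OCC#CCO | starting material
2 | 4-[(tert-butyldiphenylsilyl)oxy]but-2-yn-1-ol | OCC#CCO[Si](c1ccccc1)(c1ccccc1)C(C)(C)C | intermediate
3 | sodium cyclic vinylalanate of 2 (five-membered Al–O–CH2–CH=C ring, two 2-methoxyethoxy groups on Al) | COCCO[Al-]1(OCCOC)OCC=C1CO[Si](c2ccccc2)(c2ccccc2)C(C)(C)C.[Na+] | intermediate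
4 | (Z)-4-[(tert-butyldiphenylsilyl)oxy]-3-iodobut-2-en-1-ol | OC/C=C(\I)CO[Si](c1ccccc1)(c1ccccc1)C(C)(C)C | intermediate
5 | (Z)-4-[(tert-butyldiphenylsilyl)oxy]-3-iodobut-2-enal | O=C/C=C(\I)CO[Si](c1ccccc1)(c1ccccc1)C(C)(C)C | intermediate
6 | (R)-4-benzyloxazolidin-2-one | O=C1N[C@H](Cc2ccccc2)CO1 | starting material
7 | methyl 4-chloro-4-oxobutanoate | COC(=O)CCC(Cl)=O | starting material
8 | methyl 4-[(R)-4-benzyl-2-oxooxazolidin-3-yl]-4-oxobutanoate | COC(=O)CCC(=O)N1[C@H](Cc2ccccc2)COC1=O | intermediate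
9 | methyl (3S,4R,5Z)-3-[(R)-4-benzyl-2-oxooxazolidine-3-carbonyl]-7-[(tert-butyldiphenylsilyl)oxy]-6-iodo-4-[(trimethylsilyl)oxy]hept-5-enoate | COC(=O)C[C@@H]([C@@H](O[Si](C)(C)C)/C=C(\I)CO[Si](c1ccccc1)(c1ccccc1)C(C)(C)C)C(=O)N1[C@H](Cc2ccccc2)COC1=O | intermediate
10 | methyl (3S,4R,5Z)-3-[(R)-4-benzyl-2-oxooxazolidine-3-carbonyl]-7-[(tert-butyldiphenylsilyl)oxy]-4-hydroxy-6-iodohept-5-enoate | COC(=O)C[C@@H]([C@@H](O)/C=C(\I)CO[Si](c1ccccc1)(c1ccccc1)C(C)(C)C)C(=O)N1[C@H](Cc2ccccc2)COC1=O | intermediate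
11 | (R)-4-benzyl-3-{(2R,3S)-2-[(Z)-3-[(tert-butyldiphenylsilyl)oxy]-2-iodoprop-1-en-1-yl]-5-oxooxolane-3-carbonyl}oxazolidin-2-one | C1C(=O)O[C@@H](/C=C(\I)CO[Si](c2ccccc2)(c2ccccc2)C(C)(C)C)[C@H]1C(=O)N1[C@H](Cc2ccccc2)COC1=O | intermediate
12 | (2R,3S)-2-[(Z)-3-[(tert-butyldiphenylsilyl)oxy]-2-iodoprop-1-en-1-yl]-5-oxooxolane-3-carboxylic acid | C1C(=O)O[C@@H](/C=C(\I)CO[Si](c2ccccc2)(c2ccccc2)C(C)(C)C)[C@H]1C(=O)O | intermediate
13 | (R)-(2-methyloxiran-2-yl)methanol ((R)-2-methylglycidol) | C[C@@]1(CO)CO1 | starting material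
14 | (R)-2-methyl-3-(phenylsulfonyl)propane-1,2-diol | O=S(=O)(c1ccccc1)C[C@](C)(O)CO | intermediate
15 | (R)-2-methyl-3-(phenylsulfonyl)-1,2-bis[(triethylsilyl)oxy]propane | O=S(=O)(c1ccccc1)C[C@](C)(O[Si](CC)(CC)CC)CO[Si](CC)(CC)CC | intermediate
16 | (R)-2-methyl-3-(phenylsulfonyl)-2-[(triethylsilyl)oxy]propanal | O=S(=O)(c1ccccc1)C[C@](C)(O[Si](CC)(CC)CC)C=O | intermediate
17 | (R)-triethyl{[2-methyl-1-(phenylsulfonyl)but-3-en-2-yl]oxy}silane | O=S(=O)(c1ccccc1)C[C@](C)(O[Si](CC)(CC)CC)C=C | intermediate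
18 | 1-{(2R,3S)-2-[(Z)-3-[(tert-butyldiphenylsilyl)oxy]-2-iodoprop-1-en-1-yl]-5-oxooxolane-3-carbonyl}imidazole | C1C(=O)O[C@@H](/C=C(\I)CO[Si](c2ccccc2)(c2ccccc2)C(C)(C)C)[C@H]1C(=O)n1ccnc1 | intermediate
19 | (4S,5R)-5-[(Z)-3-[(tert-butyldiphenylsilyl)oxy]-2-iodoprop-1-en-1-yl]-4-{(3R)-3-methyl-2-(phenylsulfonyl)-3-[(triethylsilyl)oxy]pent-4-enoyl}oxolan-2-one (both C9 epimers) | C1C(=O)O[C@@H](/C=C(\I)CO[Si](c2ccccc2)(c2ccccc2)C(C)(C)C)[C@H]1C(=O)C([C@](C)(O[Si](CC)(CC)CC)C=C)S(=O)(=O)c1ccccc1 | intermediate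
20 | (4S,5R)-5-[(Z)-3-[(tert-butyldiphenylsilyl)oxy]-2-iodoprop-1-en-1-yl]-4-{(S)-3-methyl-3-[(triethylsilyl)oxy]pent-4-enoyl}oxolan-2-one | C1C(=O)O[C@@H](/C=C(\I)CO[Si](c2ccccc2)(c2ccccc2)C(C)(C)C)[C@H]1C(=O)C[C@](C)(O[Si](CC)(CC)CC)C=C | intermediate
21 | (4R,5R)-5-[(Z)-3-[(tert-butyldiphenylsilyl)oxy]-2-iodoprop-1-en-1-yl]-4-{(1R,3S)-1-hydroxy-3-methyl-3-[(triethylsilyl)oxy]pent-4-en-1-yl}oxolan-2-one | C1C(=O)O[C@@H](/C=C(\I)CO[Si](c2ccccc2)(c2ccccc2)C(C)(C)C)[C@H]1[C@H](O)C[C@](C)(O[Si](CC)(CC)CC)C=C | intermediate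
22 | (R)-2-methylbutanoic acid | CC[C@@H](C)C(=O)O | starting material
23 | (R)-2-methylbutanoic 2,4,6-trichlorobenzoic anhydride | CC[C@@H](C)C(=O)OC(=O)c1c(Cl)cc(Cl)cc1Cl | intermediate
24 | (1R,3S)-1-{(2R,3R)-2-[(Z)-3-[(tert-butyldiphenylsilyl)oxy]-2-iodoprop-1-en-1-yl]-5-oxooxolan-3-yl}-3-methyl-3-[(triethylsilyl)oxy]pent-4-en-1-yl (R)-2-methylbutanoate (seco vinyl iodide) | C1C(=O)O[C@@H](/C=C(\I)CO[Si](c2ccccc2)(c2ccccc2)C(C)(C)C)[C@H]1[C@H](OC(=O)[C@H](C)CC)C[C@](C)(O[Si](CC)(CC)CC)C=C | intermediate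
25 | carbon monoxide | [C-]#[O+] | starting material
26 | B-alkyl-9-BBN borane of 24 (9-borabicyclo[3.3.1]nonan-9-yl on C2) | C1C(=O)O[C@@H](/C=C(\I)CO[Si](c2ccccc2)(c2ccccc2)C(C)(C)C)[C@H]1[C@H](OC(=O)[C@H](C)CC)C[C@](C)(O[Si](CC)(CC)CC)CCB1C2CCCC1CCC2 | intermediate
27 | (3aR,4R,6R,11aS,Z)-10-{[(tert-butyldiphenylsilyl)oxy]methyl}-6-methyl-2,9-dioxo-6-[(triethylsilyl)oxy]-2,3,3a,4,5,6,7,8,9,11a-decahydrocyclodeca[b]furan-4-yl (R)-2-methylbutanoate (ten-membered enone) | C1C(=O)O[C@H]2/C=C(/CO[Si](c3ccccc3)(c3ccccc3)C(C)(C)C)C(=O)CC[C@@](C)(O[Si](CC)(CC)CC)C[C@@H](OC(=O)[C@H](C)CC)[C@@H]12 | intermediate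
28 | 3,10-epoxy 3-O-methyl ketal of desilylated 27 (6S,7R,8R,10R; C3 fixed by the bridge) | C1C(=O)O[C@H]2/C=C(/CO[Si](c3ccccc3)(c3ccccc3)C(C)(C)C)[C@]4(OC)CC[C@@](C)(O4)C[C@@H](OC(=O)[C@H](C)CC)[C@@H]12 | intermediate
29 | 28 with a dimethylaminomethyl group on C11 (both C11 epimers) | CN(C)CC1C(=O)O[C@H]2/C=C(/CO[Si](c3ccccc3)(c3ccccc3)C(C)(C)C)[C@]4(OC)CC[C@@](C)(O4)C[C@@H](OC(=O)[C@H](C)CC)[C@@H]12 | intermediate
30 | N-methyl quaternary ammonium iodide of 29 | C[N+](C)(C)CC1C(=O)O[C@H]2/C=C(/CO[Si](c3ccccc3)(c3ccccc3)C(C)(C)C)[C@]4(OC)CC[C@@](C)(O4)C[C@@H](OC(=O)[C@H](C)CC)[C@@H]12.[I-] | intermediate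
31 | 28 with the exocyclic C11=C13 methylene | C=C1C(=O)O[C@H]2/C=C(/CO[Si](c3ccccc3)(c3ccccc3)C(C)(C)C)[C@]4(OC)CC[C@@](C)(O4)C[C@@H](OC(=O)[C@H](C)CC)[C@@H]12 | intermediate
32 | (3aR,4R,6R,11aS,Z)-6-hydroxy-10-(hydroxymethyl)-6-methyl-3-methylidene-2,9-dioxo-2,3,3a,4,5,6,7,8,9,11a-decahydrocyclodeca[b]furan-4-yl (R)-2-methylbutanoate | C=C1C(=O)O[C@H]2/C=C(/CO)C(=O)CC[C@@](C)(O)C[C@@H](OC(=O)[C@H](C)CC)[C@@H]12 | target

Total step count: 19. Longest linear sequence: 14 steps (steps 1–3, 5, 6 and 11–19); the sulfone branch (steps 7–10) and step 4 are convergent.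

Steps most likely to fail:

- Step 15. The borane may couple between molecules (oligomers), lose boron by protonation before the acyl complex captures it, or the acyl complex may be intercepted by hydroxide. Fallback from 24 to 27 by a polar ring closure at C3–C4: rhodium-catalysed linear hydroformylation of the vinyl group (Rh(acac)(CO)2, Xantphos, CO/H2, toluene, 60 °C) should give the C3 aldehyde F1. Intramolecular Nozaki–Hiyama–Kishi addition of the C4 iodide to C3 (CrCl2, NiCl2 cat., DMSO/THF, high dilution) should then give the ring-closed C3 allylic alcohol F2 as either epimer, and Dess–Martin oxidation returns to the route at 27.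

- Step 11. The carbanion next to the fully substituted C10 is hindered and basic, so acyl substitution may be slow and the acyl imidazolide may instead be deprotonated at C7, with epimerisation or β-elimination of the lactone oxygen. Fallback from 12 to 19 by carbonyl addition and oxidation: BH3·SMe2 reduces the acid chemoselectively to the hydroxymethyl lactone F3, Dess–Martin oxidation gives the aldehyde F4, the lithio derivative of 17 (one equivalent) adds at −78 °C to give the β-hydroxy sulfone F5 as a mixture of epimers, and a second Dess–Martin oxidation returns to the route at 19.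

- Step 13. Facial selectivity may be poor, or the C8 alkoxide may attack the lactone and shift the ring to O8. Fallback from 20 by reagent control: reduction with catecholborane catalysed by (S)-1-methyl-3,3-diphenyltetrahydro-1H,3H-pyrrolo[1,2-c][1,3,2]oxazaborole (toluene, −78 °C; C7 as the large group) leaves a neutral boron alkoxide and returns to the route at 21. Any C8 epimer F6 is not lost, because Mitsunobu esterification with 22 (PPh3, DIAD) inverts C8 and returns to the route at 24.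

Further compounds
F1 | step 15 | (1R,3R)-1-{(2R,3R)-2-[(Z)-3-[(tert-butyldiphenylsilyl)oxy]-2-iodoprop-1-en-1-yl]-5-oxooxolan-3-yl}-3-methyl-6-oxo-3-[(triethylsilyl)oxy]hexyl (R)-2-methylbutanoate | C1C(=O)O[C@@H](/C=C(\I)CO[Si](c2ccccc2)(c2ccccc2)C(C)(C)C)[C@H]1[C@H](OC(=O)[C@H](C)CC)C[C@](C)(O[Si](CC)(CC)CC)CCC=O
F2 | step 15 | C3 allylic alcohol corresponding to 27 (hydroxyl in place of the C3 ketone, either C3 epimer) | C1C(=O)O[C@H]2/C=C(/CO[Si](c3ccccc3)(c3ccccc3)C(C)(C)C)C(O)CC[C@@](C)(O[Si](CC)(CC)CC)C[C@@H](OC(=O)[C@H](C)CC)[C@@H]12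
F3 | step 11 | (4R,5R)-5-[(Z)-3-[(tert-butyldiphenylsilyl)oxy]-2-iodoprop-1-en-1-yl]-4-(hydroxymethyl)oxolan-2-one | C1C(=O)O[C@@H](/C=C(\I)CO[Si](c2ccccc2)(c2ccccc2)C(C)(C)C)[C@H]1CO
F4 | step 11 | (2R,3S)-2-[(Z)-3-[(tert-butyldiphenylsilyl)oxy]-2-iodoprop-1-en-1-yl]-5-oxooxolane-3-carbaldehyde | C1C(=O)O[C@@H](/C=C(\I)CO[Si](c2ccccc2)(c2ccccc2)C(C)(C)C)[C@H]1C=O
F5 | step 11 | (4R,5R)-5-[(Z)-3-[(tert-butyldiphenylsilyl)oxy]-2-iodoprop-1-en-1-yl]-4-{(3R)-1-hydroxy-3-methyl-2-(phenylsulfonyl)-3-[(triethylsilyl)oxy]pent-4-en-1-yl}oxolan-2-one (C8 and C9 epimers) | C1C(=O)O[C@@H](/C=C(\I)CO[Si](c2ccccc2)(c2ccccc2)C(C)(C)C)[C@H]1C(O)C([C@](C)(O[Si](CC)(CC)CC)C=C)S(=O)(=O)c1ccccc1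
F6 | step 13 | (4R,5R)-5-[(Z)-3-[(tert-butyldiphenylsilyl)oxy]-2-iodoprop-1-en-1-yl]-4-{(1S,3S)-1-hydroxy-3-methyl-3-[(triethylsilyl)oxy]pent-4-en-1-yl}oxolan-2-one (C8 epimer of 21) | C1C(=O)O[C@@H](/C=C(\I)CO[Si](c2ccccc2)(c2ccccc2)C(C)(C)C)[C@H]1[C@@H](O)C[C@](C)(O[Si](CC)(CC)CC)C=C
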